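# Proposed synthesis of 2',3',4',5,7,8-hexamethoxyflavone (19) by Moore benzannulation of a furyl squarate adduct

## Analysis of the target

The target 19 is a flavone: a 4H-chromen-4-one (benzo ring A fused to pyranone ring C) carrying a 2,3,4-trimethoxyphenyl group (ring B) on C2. It has no stereocentre, so every selectivity question is one of regiochemistry. The six aryl methyl ethers are robust, but the C5 methoxyl, peri to the C4 carbonyl, is the first to be lost to Lewis acids, and the pyranone is a vinylogous ester that strong aqueous base can open. Late steps should therefore be mild and free of Lewis acids. Ring B is easy, because it is contained complete in the commercial aldehyde 14. The difficulty is ring A, a benzene with five substituents: oxygen on C5, C7, C8 and C8a, carbon on C4a, and hydrogen only on C6. The usual 1,3,5-trioxygenated building blocks give the 5,7-pattern and leave C6 and C8 as two similarly activated CH positions, so adding the C8 oxygen to a finished ring raises a C6/C8 choice. The strategy reads C5–C6–C7–C8 (O, H, OMe, O) as the four carbons of the mono-methoxy cyclobutenedione 3, and the C8a–C4a edge with O1 as the C2=C3 bond of furan 4. The remaining CH=CH of the furan is then a latent C4 aldehyde plus one sacrificial carbon.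

## Retrosynthetic reasoning

**Ring C, O1–C2.** The last bond cut in 19 is O1–C2, which leads back to the ortho-hydroxyaryl ynone 18. This cut is preferred over C2–C1' or C3–C4 because it keeps ring B, C2 and C3 together as one alkyne unit. The forward reaction is a conjugate addition of the phenol oxygen to the alkyne carbon that bears ring B. It must close the six-membered ring at the β-carbon (6-endo) and not a five-membered ring at the α-carbon.

**C3–C4 and the oxidation level of C4.** Ynone 18 is taken back to the propargylic alcohol 17, which is cut at the carbinol–alkyne bond into the salicylaldehyde 13 and the acetylide 16 of alkyne 15. This divides the molecule into a ring-A half and a ring-B half of similar size. Alkyne 15 comes from 14 by a one-carbon homologation. Forward, an acetylide adds to an aldehyde and the doubly activated alcohol is oxidised.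

**Ortho-hydroxy aldehyde to benzofuran.** In 13 the formyl carbon (future C4) and the phenol oxygen (future O1) sit on neighbouring ring carbons. They are joined retrosynthetically through one extra carbon into the furan ring of 10. Forward, they are released by oxidative cleavage of the furan C2=C3 bond via ozonide 11 and formate 12. The reconnection does not save steps; it turns the C4a–C8a edge into a furan double bond, which the benzannulation needs as its third π component.

**Methyl ethers on C5 and C8.** The methoxyls of 10 at benzofuran C4 and C7 are cut back to the hydroquinone 9. The third methoxyl is left alone because it arrives with the four-membered ring.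

**Ring A, the C5–C4a bond (key disconnection).** Hydroquinone 9 is the enol form of dienone 8, which is opened between benzofuran C4 and C3a to the dienylketene 7. Joining the ketene carbon to the hydroxyl-bearing carbon then gives the cyclobutenone 6. Cutting here puts all four oxygenated or hydrogen-bearing carbons of ring A into one small-ring piece whose substitution is fixed before any benzene ring exists. Forward, a thermal 4π opening and a 6π closure must follow each other, with the furyl group turned towards the ketene.

**C8–C8a.** Cyclobutenone 6 is cut at the bond between the carbinol carbon and furan C2 into 2-lithiofuran 5 (from furan 4) and the dione 3. The forward addition must occur at the carbonyl next to the methoxy-bearing carbon. That carbonyl is the more ketone-like of the two, the other being a vinylogous ester.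

**Hydrogen on C6.** Dione 3 goes back through hydroxy ketone 2 to dimethyl squarate 1. One of the two equivalent carbonyls is reduced and the resulting allylic alcohol is transposed with loss of one methoxyl, so the reduced carbon ends as the vinyl CH.

## Alternatives that were turned down

**Alternative 1:** Ring C is cut at O1–C8a and C4–C4a. Ring A then enters as the aryne A2 (3,5-dimethoxybenzyne), and the O1–C2–C3–C4 unit with ring B enters as the aroylketene A4, set free by thermal cycloreversion of the dioxinone A3. In the forward key step the ketone oxygen of A4 adds to the aryne carbon remote from the flanking methoxyl. The aryl anion so formed, ortho to that methoxyl, is acylated by the ketene carbon, which closes ring C and gives the flavone A1.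
- For: it is the most convergent plan, it forms two bonds and a ring in one operation, and the polarisation of a 3-alkoxy aryne puts oxygen and carbon on the correct ring carbons. A1 would be reached in fewer steps than 18 is here.
- Against: A1 carries hydrogen on C8. An aryne that already held the C8 methoxyl would have alkoxy groups beside both aryne carbons and would lose its directing bias. The C8 oxygen would therefore have to be introduced on A1 itself, where C6 and C8 are each flanked by two oxygens. A workable sequence (selective cleavage of the C5 ether, para-hydroxylation of the 5-phenol in competition with the ortho position C6, double methylation) adds at least three steps. The two reactive partners are also generated under different regimes (fluoride-induced elimination for A2, heat for A4), and each can be consumed by itself or by the other's precursor.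
- Comparison: this alternative is stronger on convergence and on step count to a flavone core. The chosen route is longer, but all four oxygens of ring A are in place by construction and no C–H oxidation of an assembled flavone is needed.

**Alternative 2:** Ring A is cut at C4a–C8a back to the open-chain tetracarbonyl ester A6, a cinnamoyl triketide. In the forward key step the chain methylene flanked by the cinnamoyl carbonyl and the next ketone (the future C4a) attacks the ester carbon (the future C8a) in a Claisen condensation. Aromatisation gives the chalcone A5.
- For: the plan follows the biosynthesis and builds ring A from an acyclic chain without substitution on an arene. The 1,3,5-trioxygenated ring of A5 is symmetric, so the later closure of ring C has no regiochemical question. No organolithium or ozone is needed, and on that point it is the gentler plan.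
- Against: without an enzyme to fold the chain, A6 is hard to prepare as a defined compound and exists as a mixture of enol forms. It can also cyclise by aldol condensation or by lactonisation to a pyranone in competition with the Claisen mode. A5 again lacks the C8 oxygen and carries three free phenols that need differentiation. Oxidative closure to the flavone, selective methylation and a C8 hydroxylation would all follow.
- Comparison: it is weaker than the chosen route in both control and step economy. The chosen route replaces an unguided folding with two electrocyclic steps whose regiochemistry is fixed by the constitution of 6.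

**Alternative 3:** Ring B is cut at C1'–C2' and C5'–C6' by a retro-(4+2) into the 2-ethynylchromone A8 and 3,4-dimethoxyfuran A9. Forward, the cycloaddition gives an oxygen-bridged cyclohexadiene. Acid opens the bridge so that ring B aromatises as the 2'-phenol A7, and one O-methylation then gives 19.
- For: the plan ends one step from the target, ring C is complete before the key step so no 5-exo/6-endo question arises, and the free 2'-hydroxyl is a handle for analogues. On the end game it is stronger than the chosen route.
- Against: ring B is the one part of the target that can be bought complete (14), so the key step builds what needs no building. A8 still contains the whole 5,7,8-trioxygenated ring A and needs its own multi-step synthesis, which leaves the real problem unsolved. A9 also needs several steps. Furan–alkyne cycloadditions are reversible, and an electron-rich furan with a moderately activated alkyne is not a strongly matched pair. The bridge can open towards C2' or C5', and both cations are stabilised by a methoxyl, so the 2'- versus 5'-phenol outcome is not secured.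
- Comparison: the chosen route spends its key step on ring A, where the difficulty lies, and takes ring B from 14 unchanged.

Key step: step 4

Assumption: the target has no stereocentre; the stereogenic intermediates 2, 6, 8, 11 and 17 are racemic (the SMILES of 11 shows one enantiomer), and hydroquinone 9 is taken into step 5 as crude material under argon.

## Route

Step 1
Reactants: 1 dimethyl squarate (3,4-dimethoxycyclobut-3-ene-1,2-dione)
Product: 2 4-hydroxy-2,3-dimethoxycyclobut-2-en-1-one (racemic)
Conditions: LiAlH(OtBu)3 (1.1 equiv), THF, –78 °C; then H2O
Reagents that add atoms: none
Why: Carbonyl 1,2-reduction by a bulky alkoxyaluminium hydride that carries a single hydride; after one addition the remaining carbonyl of the alkoxide is a deactivated vinylogous ester, so reduction should stop at the hydroxy ketone. The carbinol centre forms as a racemate and disappears in step 2.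

Step 2
Reactants: 2 4-hydroxy-2,3-dimethoxycyclobut-2-en-1-one
Product: 3 3-methoxycyclobut-3-ene-1,2-dione
Conditions: conc. aq. HCl (cat.), CH2Cl2, rt; used promptly
Reagents that add atoms: water, O
Why: Acid-catalysed allylic transposition with enol ether hydrolysis, the standard passage from squarate 1,2-adducts to cyclobutenediones: the C4 hydroxyl ionises with help from the C2 methoxyl through the C2=C3 bond, water adds at C2 and methanol is lost, so C2 becomes the new carbonyl and C4 keeps its hydrogen as the vinyl CH. The oxygen count is unchanged because the hydroxyl that leaves as water is replaced by water at C2.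

Step 3
Reactants: 3 3-methoxycyclobut-3-ene-1,2-dione; 4 furan
Product: 6 4-(furan-2-yl)-4-hydroxy-3-methoxycyclobut-2-en-1-one (racemic), via 2-lithiofuran 5 (not isolated)
Conditions: 4, n-BuLi, THF, –78 to 0 °C; cooled to –78 °C and added to 3 in THF; aq. NH4Cl at –78 °C
Reagents that add atoms: none
Why: C2 lithiation of furan, then 1,2-addition of the organolithium to a cyclobutenedione. In 3 the C1 carbonyl is a vinylogous ester (conjugated with the methoxyl through C4=C3) while C2 is a cross-conjugated ketone next to the methoxy-bearing carbon, so addition should occur at C2; this is the regiochemistry that later places hydrogen on C6 and methoxyl on C7 of the flavone. Inverse addition and a cold quench keep the alkoxide from ring opening or a second addition; the carbinol centre is racemic and is lost in step 4.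

Step 4
Reactants: 6 4-(furan-2-yl)-4-hydroxy-3-methoxycyclobut-2-en-1-one
Product: 9 6-methoxy-1-benzofuran-4,7-diol, via (3Z)-4-(furan-2-yl)-4-hydroxy-3-methoxybuta-1,3-dien-1-one 7 (not isolated), via 7-hydroxy-6-methoxy-1-benzofuran-4(3aH)-one 8 (not isolated)
Conditions: degassed p-xylene (0.02 M), 138 °C, argon; crude 9 kept under argon and used at once
Reagents that add atoms: none
Why: Heating opens the cyclobutenone by a thermally allowed conrotatory 4π electrocyclic cleavage of the C1–C4 bond to the dienylketene 7. The sense of conrotation is set by torquoselectivity: the C4 hydroxyl, a lone-pair donor, turns outward, so the furyl group turns inward and ends cis to the ketene-bearing carbon, (Z) at the new C3=C4 bond. In that geometry the ketene C=C, the enol double bond and the furan C2=C3 bond form a hexatriene, and a 6π electrocyclisation closes ring A as a six-membered carbocycle by bonding the ketene carbon to furan C3, giving dienone 8. Enolisation of 8 restores aromaticity and makes the sequence irreversible; the C3a stereocentre of 8 is erased and 9 has none. The closest known reaction type is the Moore rearrangement of 4-aryl- and 4-heteroaryl-4-hydroxycyclobutenones to annulated hydroquinones, which includes 2-furyl cases. The step needs outward rotation of the hydroxyl, secured by its donor character against the carbon substituent; closure at furan C3, the only carbon ortho to the point of attachment; and no capture of the ketene by a second molecule, secured by high dilution. The oxygen pattern needs no selectivity here, because the constitution of 6 already places OH, OMe, H and the ketene oxygen on benzofuran C7, C6, C5 and C4. Air is excluded because 9 is an electron-rich hydroquinone.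

Step 5
Reactants: 9 6-methoxy-1-benzofuran-4,7-diol
Product: 10 4,6,7-trimethoxy-1-benzofuran
Conditions: MeI (excess), K2CO3, degassed DMF, rt, argon
Reagents that add atoms: iodomethane, CI
Why: Williamson O-methylation of both phenols; the carbonate is basic enough for the phenols, and the furan and aryl CH positions are not alkylated. Exclusion of oxygen keeps the hydroquinone anion from oxidising to the quinone before it is capped.

Step 6
Reactants: 10 4,6,7-trimethoxy-1-benzofuran
Product: 13 2-hydroxy-3,4,6-trimethoxybenzaldehyde, via 4,6,7-trimethoxy-1-benzofuran 2,3-ozonide 11 (not isolated), via 2-formyl-3,5,6-trimethoxyphenyl formate 12 (not isolated)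
Conditions: O3 (about 1 equiv, to consumption of 10), CH2Cl2, –78 °C; Me2S, –78 °C to rt; then K2CO3 (cat.), MeOH, rt
Reagents that add atoms: ozone, [O-][O+]=O
Why: Ozonolysis of the enol-ether-like C2=C3 bond of a benzofuran by the Criegee mechanism to ozonide 11, reduction by Me2S to the aryl formate aldehyde 12, then base-catalysed methanolysis of the formate. The furan double bond is the most electron-rich and least aromatic π bond, so one equivalent of O3 at low temperature should cleave it before the methoxylated benzene ring is attacked. The new aldehyde carbon is the future C4 and the freed phenol oxygen the future O1.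

Step 7
Reactants: 14 2,3,4-trimethoxybenzaldehyde
Product: 15 1-ethynyl-2,3,4-trimethoxybenzene
Conditions: dimethyl (1-diazo-2-oxopropyl)phosphonate, K2CO3, MeOH, rt
Reagents that add atoms: dimethyl (1-diazo-2-oxopropyl)phosphonate, COP(=O)(OC)C(=[N+]=[N-])C(C)=O
Why: Ohira–Bestmann variant of the Seyferth–Gilbert homologation: methoxide deacylates the reagent, the diazomethylphosphonate anion adds to the aldehyde, and loss of phosphate and N2 followed by a 1,2-shift in the alkylidene carbene gives the terminal alkyne. Mild base at room temperature leaves the aryl methyl ethers untouched.

Step 8
Reactants: 15 1-ethynyl-2,3,4-trimethoxybenzene; 13 2-hydroxy-3,4,6-trimethoxybenzaldehyde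
Product: 17 2-[1-hydroxy-3-(2,3,4-trimethoxyphenyl)prop-2-yn-1-yl]-3,5,6-trimethoxyphenol (racemic), via lithium (2,3,4-trimethoxyphenyl)acetylide 16 (not isolated)
Conditions: 15 (2.5 equiv), n-BuLi (2.4 equiv), THF, –78 °C; 13 in THF, –78 to 0 °C; aq. NH4Cl
Reagents that add atoms: none
Why: Addition of a lithium acetylide to an aldehyde. The first equivalent of 16 is consumed by the phenol (returning 15, which is recovered) and the excess adds to the lithium phenoxide aldehyde; the carbinol centre is racemic and is oxidised away in step 9.

Step 9
Reactants: 17 2-[1-hydroxy-3-(2,3,4-trimethoxyphenyl)prop-2-yn-1-yl]-3,5,6-trimethoxyphenol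
Product: 18 1-(2-hydroxy-3,4,6-trimethoxyphenyl)-3-(2,3,4-trimethoxyphenyl)prop-2-yn-1-one
Conditions: activated MnO2 (excess), CH2Cl2, rt
Reagents that add atoms: none
Why: MnO2 oxidation of an alcohol that is both benzylic and propargylic, a class oxidised selectively under neutral heterogeneous conditions. The phenol, which becomes hydrogen-bonded to the new ketone, and the methyl ethers should be left alone.

Step 10
Reactants: 18 1-(2-hydroxy-3,4,6-trimethoxyphenyl)-3-(2,3,4-trimethoxyphenyl)prop-2-yn-1-one
Product: 19 2',3',4',5,7,8-hexamethoxyflavone [5,7,8-trimethoxy-2-(2,3,4-trimethoxyphenyl)-4H-chromen-4-one]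
Conditions: 4-(dimethylamino)pyridine (0.2 equiv), DMF, 30 °C
Reagents that add atoms: none
Why: Nucleophile-catalysed intramolecular oxa-Michael addition: the pyridine adds to the ynone β-carbon, the phenol oxygen attacks the same carbon and the catalyst is expelled, so O1–C2 forms at the carbon bearing ring B (6-endo) and not at the α-carbon (5-exo). The ketone directs conjugate addition to the β-carbon, and the aprotic medium favours this mode.

## Compound list

1 | dimethyl squarate (3,4-dimethoxycyclobut-3-ene-1,2-dione) | COC1=C(OC)C(=O)C1=O | starting material
2 | 4-hydroxy-2,3-dimethoxycyclobut-2-en-1-one (racemic) | COC1=C(OC)C(O)C1=O | intermediate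
3 | 3-methoxycyclobut-3-ene-1,2-dione | COC1=CC(=O)C1=O | intermediate
4 | furan | c1ccoc1 | starting material
5 | 2-lithiofuran (not isolated) | [Li]c1ccco1 | intermediate
6 | 4-(furan-2-yl)-4-hydroxy-3-methoxycyclobut-2-en-1-one (racemic) | COC1=CC(=O)C1(O)c1ccco1 | intermediate
7 | (3Z)-4-(furan-2-yl)-4-hydroxy-3-methoxybuta-1,3-dien-1-one (not isolated) | O=C=C/C(OC)=C(/O)c1ccco1 | intermediate
8 | 7-hydroxy-6-methoxy-1-benzofuran-4(3aH)-one (racemic, not isolated) | COC1=CC(=O)C2C=COC2=C1O | intermediate
9 | 6-methoxy-1-benzofuran-4,7-diol | COc1cc(O)c2ccoc2c1O | intermediate
10 | 4,6,7-trimethoxy-1-benzofuran | COc1cc(OC)c2ccoc2c1OC | intermediate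
11 | 4,6,7-trimethoxy-1-benzofuran 2,3-ozonide (1,2,4-trioxolane bridging the former furan C2 and C3; racemic, not isolated) | COc1cc(OC)c2c(c1OC)O[C@@H]1O[C@H]2OO1 | intermediate
12 | 2-formyl-3,5,6-trimethoxyphenyl formate (not isolated) | O=COc1c(C=O)c(OC)cc(OC)c1OC | intermediate
13 | 2-hydroxy-3,4,6-trimethoxybenzaldehyde | O=Cc1c(O)c(OC)c(OC)cc1OC | intermediate
14 | 2,3,4-trimethoxybenzaldehyde | COc1ccc(C=O)c(OC)c1OC | starting material
15 | 1-ethynyl-2,3,4-trimethoxybenzene | C#Cc1ccc(OC)c(OC)c1OC | intermediate
16 | lithium (2,3,4-trimethoxyphenyl)acetylide (not isolated) | [Li]C#Cc1ccc(OC)c(OC)c1OC | intermediate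
17 | 2-[1-hydroxy-3-(2,3,4-trimethoxyphenyl)prop-2-yn-1-yl]-3,5,6-trimethoxyphenol (racemic) | COc1ccc(C#CC(O)c2c(OC)cc(OC)c(OC)c2O)c(OC)c1OC | intermediate
18 | 1-(2-hydroxy-3,4,6-trimethoxyphenyl)-3-(2,3,4-trimethoxyphenyl)prop-2-yn-1-one | COc1ccc(C#CC(=O)c2c(OC)cc(OC)c(OC)c2O)c(OC)c1OC | intermediate
19 | 2',3',4',5,7,8-hexamethoxyflavone | COc1ccc(-c2cc(=O)c3c(OC)cc(OC)c(OC)c3o2)c(OC)c1OC | target

## Step count and least certain steps

Total step count: 10. Longest linear sequence: 9 steps (steps 1 to 6 and 8 to 10); step 7 is a one-step side branch.

**Step 4 (the key step).** The most likely failures are oxidation of the electron-rich hydroquinone during and after the hot thermolysis, and capture of the ketene by a hydroxyl group of a second molecule before it reaches the furan. Both erode the material balance without changing the regiochemistry. The fallback removes the free hydroxyl before the rearrangement. It sets out from 6, which is O-methylated at the tertiary alcohol (MeI, Ag2O, MeCN) to 4-(furan-2-yl)-3,4-dimethoxycyclobut-2-en-1-one F1. Thermolysis of F1 in p-xylene should follow the same opening and closure, the methoxyl also turning outward, and give the monophenol 6,7-dimethoxy-1-benzofuran-4-ol F2. This phenol cannot pass to a quinone without losing a methyl group. One methylation (MeI, K2CO3) converts F2 into 10, where the route is rejoined.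

**Step 6.** The likely failure is over-oxidation: ozone attacking the tetra-oxygenated benzene ring in competition with the furan double bond, because both are electron-rich. The fallback replaces the dipolar cleavage by a stepwise dihydroxylation and glycol cleavage. It sets out from 10, which OsO4 (cat.) with N-methylmorpholine N-oxide in acetone/water should dihydroxylate only at the enol ether bond, giving cis-4,6,7-trimethoxy-2,3-dihydro-1-benzofuran-2,3-diol F3. NaIO4 then cleaves the glycol to the aryl formate 12, which is methanolysed to 13 as in the route.

**Step 8.** The likely failure is incomplete addition, because the ortho phenoxide and the ortho and para methoxyls lower the electrophilicity of the aldehyde, and because the dianionic adduct may be poorly soluble. The fallback masks the phenol. It sets out from 13, which with MOMCl and i-Pr2NEt gives 3,4,6-trimethoxy-2-(methoxymethoxy)benzaldehyde F4. One equivalent of 16 adds to give 1-[3,4,6-trimethoxy-2-(methoxymethoxy)phenyl]-3-(2,3,4-trimethoxyphenyl)prop-2-yn-1-ol F5, and MnO2 oxidises this to 1-[3,4,6-trimethoxy-2-(methoxymethoxy)phenyl]-3-(2,3,4-trimethoxyphenyl)prop-2-yn-1-one F6. HCl in MeOH removes the acetal and returns the route to 18.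

**Step 10.** The likely failure is closure at the α-carbon (5-exo) competing with the 6-endo mode, since both are geometrically open to the phenoxide. The fallback makes the closure an addition–elimination at a carbon that is the only electrophilic site. It sets out from 18, to which Et2NH in EtOH adds in conjugate fashion to give (E)-3-(diethylamino)-1-(2-hydroxy-3,4,6-trimethoxyphenyl)-3-(2,3,4-trimethoxyphenyl)prop-2-en-1-one F7. Warming F7 with a little acid lets the phenol displace the amine at the β-carbon, which can only form the six-membered ring, and gives 19.

## Further compounds

F1 | step 4 | 4-(furan-2-yl)-3,4-dimethoxycyclobut-2-en-1-one (racemic) | COC1=CC(=O)C1(OC)c1ccco1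
F2 | step 4 | 6,7-dimethoxy-1-benzofuran-4-ol | COc1cc(O)c2ccoc2c1OC
F3 | step 6 | cis-4,6,7-trimethoxy-2,3-dihydro-1-benzofuran-2,3-diol (racemic) | COc1cc(OC)c2c(c1OC)O[C@H](O)[C@@H]2O
F4 | step 8 | 3,4,6-trimethoxy-2-(methoxymethoxy)benzaldehyde | COCOc1c(C=O)c(OC)cc(OC)c1OC
F5 | step 8 | 1-[3,4,6-trimethoxy-2-(methoxymethoxy)phenyl]-3-(2,3,4-trimethoxyphenyl)prop-2-yn-1-ol (racemic) | COCOc1c(C(O)C#Cc2ccc(OC)c(OC)c2OC)c(OC)cc(OC)c1OC
F6 | step 8 | 1-[3,4,6-trimethoxy-2-(methoxymethoxy)phenyl]-3-(2,3,4-trimethoxyphenyl)prop-2-yn-1-one | COCOc1c(C(=O)C#Cc2ccc(OC)c(OC)c2OC)c(OC)cc(OC)c1OC
F7 | step 10 | (E)-3-(diethylamino)-1-(2-hydroxy-3,4,6-trimethoxyphenyl)-3-(2,3,4-trimethoxyphenyl)prop-2-en-1-one | CCN(CC)/C(=C/C(=O)c1c(O)c(OC)c(OC)cc1OC)c1ccc(OC)c(OC)c1OC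
A1 | alternative 1 | 5,7-dimethoxy-2-(2,3,4-trimethoxyphenyl)-4H-chromen-4-one | COc1cc(OC)c2c(c1)oc(-c1ccc(OC)c(OC)c1OC)cc2=O
A2 | alternative 1 | 3,5-dimethoxybenzyne (1,2-didehydro-3,5-dimethoxybenzene) | COC1=CC(OC)=CC#C1
A3 | alternative 1 | 2,2-dimethyl-6-(2,3,4-trimethoxyphenyl)-4H-1,3-dioxin-4-one | COc1ccc(C2=CC(=O)OC(C)(C)O2)c(OC)c1OC
A4 | alternative 1 | 3-oxo-3-(2,3,4-trimethoxyphenyl)prop-1-en-1-one (aroylketene) | COc1ccc(C(=O)C=C=O)c(OC)c1OC
A5 | alternative 2 | (E)-1-(2,4,6-trihydroxyphenyl)-3-(2,3,4-trimethoxyphenyl)prop-2-en-1-one | COc1ccc(/C=C/C(=O)c2c(O)cc(O)cc2O)c(OC)c1OC
A6 | alternative 2 | methyl (E)-3,5,7-trioxo-9-(2,3,4-trimethoxyphenyl)non-8-enoate | COC(=O)CC(=O)CC(=O)CC(=O)/C=C/c1ccc(OC)c(OC)c1OC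
A7 | alternative 3 | 2-(2-hydroxy-3,4-dimethoxyphenyl)-5,7,8-trimethoxy-4H-chromen-4-one | COc1ccc(-c2cc(=O)c3c(OC)cc(OC)c(OC)c3o2)c(O)c1OC
A8 | alternative 3 | 2-ethynyl-5,7,8-trimethoxy-4H-chromen-4-one | C#Cc1cc(=O)c2c(OC)cc(OC)c(OC)c2o1
A9 | alternative 3 | 3,4-dimethoxyfuran | COc1cocc1OC
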